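The readings stem from a simulated flask for an exercise; scatter was added.

The excess of D in this flask is 0.200 equiv over G, the limiting reagent, so each G that reacts eats into a thin cushion of D, and a curve first order in G will not carry you to the asked time.

| flask | G | D | remark | time | volume of the second phase over the first |
|---|---|---|---|---|---|
| midnight | 1 M | 1.2 equiv | the very flask that is asked about, followed so far |  |  |
| autumn | 1 M | 1.8 equiv | run made earlier |  |  |
| flask | 1.0 M | 1.20 equiv |  | 20 min | 2.0 |

| run | time / min | Q / % | G / % |
|---|---|---|---|
| midnight | 0.833 | 1.4 | 98.7 |
| midnight | 1.50 | 3.4 | 97.6 |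
| midnight | 2.50 | 4.9 | 94.2 |
| midnight | 3.00 | 6.0 | 92.8 |
| midnight | 4.00 | 9.0 | 90.9 |
| midnight | 5.00 | 11.7 | 88.4 |
| midnight | 6.00 | 13.8 | 86.3 |
| autumn | 2.00 | 6.2 | 93.9 |
| autumn | 4.00 | 12.8 | 86.7 |
| autumn | 6.00 | 19.2 | 79.7 |
| autumn | 8.00 | 24.7 | 75.1 |
| autumn | 10.0 | 30.4 | 69.3 |
| autumn | 12.0 | 34.0 | 64.4 |
| autumn | 15.0 | 39.7 | 57.8 |

(readings scatter by 0.5 percentage points)

- in the second phase: D; everything else is in the first
- charges count per volume of the first phase; a concentration in a rate is the amount of a species over the volume of its own phase; every rate counts per litre of the first phase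
- the earlier runs were read with a standard deviation of 0.5 percentage points
- the earlier runs hold the two phases in the same ratio of volumes as the flask asked about

1. the Q standing at 20 min, as a percentage of the G charged
2. part of the G charged that has reacted at 20 min

Suppose D crosses fast, so that the part of it beside G is always a fixed share of the D left. With r the fraction of G left and e the equivalents charged, the rate is then a pace κ times r times the D left, and the following clock rises evenly with time:

c = ln[(e − 1 + r)/(e r)] / (e − 1) = κ t

Autumn's last reading gives c_a = 0.351, so κ = 0.0234 min⁻¹, and you would expect 37.1 % of G reacted in the flask.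

But midnight's last reading gives c_m = 0.131, so κ = 0.0218 min⁻¹, which is lower. The two runs differ in D as well as in length, so what follows is one way to read the gap, not a proof: if D needs time to cross, a fixed delay costs a short run more than a long one. So start the clock late, c = κ(t − τ), and use both readings:

κ = (c_a − c_m)/(t_a − t_m) = 0.0245 min⁻¹, the pace

τ = 0.676 min

These are readings, each resting on two points with a scatter of 0.5 percentage points. Still, the delay is short against 20 min, so an error in it costs little. The flask's clock reaches 0.473, which means 37.4 % reacted.

Yet reacted need not mean Q: autumn's last readings of G and Q fall short of the charge by 2.5 points, a gap that carries their scatter. Taking that same gap, although autumn differs from the flask in D and in time, I expect Q near 34.9 %.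

The forecast, a little above my figures, says Q 35.5 % and 37.5 % reacted, on the ground that “the reaction looks first order in G and in D”.

The flask gives Q 34.8 % and 37.2 % reacted, against the clock's 37.4 %.

    G + X → Q (k = 0.0500 L mol⁻¹ min⁻¹)
    X ⇌ D, rate k2*([X] - [D]/K2) per volume of the first phase (partition coefficient = 0.510, kL = 0.730 min⁻¹)
    Q ⇌ E (K = 0.200, k = 0.00790 min⁻¹)

Carried to the same flask read at 50 min, the same pace and delay give 62.2 % reacted, and that flask stands at 62.1 %. At 20.0 min the asked flask makes Q 7.04 times faster than it uses Q up, net, and the half-life of Q by its forward step is 88 min, long against 20 min. What has reacted and is not Q stands as E, at 2.39 %.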